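**Retrosynthetic overview**
1. The O4-protected target is cut by a Suzuki–Miyaura disconnection at the diene single bond between the first trisubstituted alkene and the central alkene, giving a butenolide vinyl iodide and a bis-furan dienyl boronate; fluoride removal of a 2-(trimethylsilyl)ethyl group at O4 is the last step.
2. The butenolide comes from a three-component annulation of carbon dioxide, ethylidenetriphenylphosphorane and an (R)-α-triflyloxy ester: ylide carboxylation (C2–C3), carboxylate SN2 with inversion (O1–C5), then intramolecular Wittig olefination of the ester carbonyl (C3=C4).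
3. Enabling feature: in the 4-hydroxyfuran-2(5H)-one ring the sp3 carbon C5 is bonded to both the ring oxygen O1 and the enol carbon C4. The ring is therefore a propanoate unit O1–C2–C3 (O1 and C3 both nucleophilic in a phosphonio carboxylate) joined to an α-oxy ester unit C4–C5 (both electrophilic), and the ester alkoxy group stays on C4 as the protecting group.
4. The (R)-α-hydroxy ester comes from pent-4-yn-1-ol (carboalumination/iodination, oxidation, auxiliary-controlled α-hydroxylation, transesterification). The boronate comes from 3-bromofuran and 4-bromofuran-2-carbaldehyde (addition, deoxygenation, Negishi coupling, cross-metathesis, boron-Wittig olefination).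
5. Ring order: both furans are bought as rings; the butenolide is the only ring formed (step 7).

Key step: step 7

Remark: the target is treated as the 4-hydroxy (enol) tautomer; its ring atoms are called O1, C2 (lactone C=O), C3 (C–CH3), C4 (C–OH) and C5, and the SMILES is read as (S) at C5 with an all-(E) triene.

**Route**

Step 1
Reactants: 1 pent-4-yn-1-ol
Product: 3 (E)-5-iodo-4-methylpent-4-en-1-ol, via alkenylalane 2 (not isolated)
Conditions: AlMe3 (3 equiv), Cp2ZrCl2 (0.25 equiv), CH2Cl2, 0 °C to rt; then I2, THF, −30 to 0 °C; aq. K2CO3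
Reagents that add atoms: trimethylaluminium, C[Al](C)C; iodine, II
Why: Negishi carboalumination: zirconium-catalysed syn addition of methyl–aluminium across the alkyne puts methyl on the internal carbon, and iodinolysis with retention gives the (E)-vinyl iodide.

Step 2
Reactants: 3 (E)-5-iodo-4-methylpent-4-en-1-ol
Product: 5 (E)-5-iodo-4-methylpent-4-enoic acid, via aldehyde 4 (not isolated)
Conditions: TEMPO (0.2 equiv), PhI(OAc)2 (2.2 equiv), MeCN/H2O, rt
Reagents that add atoms: water, O
Why: Oxoammonium (TEMPO) oxidation takes the primary alcohol through the aldehyde hydrate to the acid without touching the vinyl iodide.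

Step 3
Reactants: 5 (E)-5-iodo-4-methylpent-4-enoic acid; 6 (R)-4-benzyl-1,3-oxazolidin-2-one
Product: 8 (R)-4-benzyl-3-[(E)-5-iodo-4-methylpent-4-enoyl]-1,3-oxazolidin-2-one, via mixed pivalic anhydride 7 (not isolated)
Conditions: t-BuCOCl, Et3N, THF, −20 °C; then 6, LiCl, rt
Reagents that add atoms: none
Why: N-Acylation of the oxazolidinone through the mixed pivalic anhydride, with lithium chloride activating the auxiliary, is the standard way to attach it.

Step 4
Reactants: 8 (R)-4-benzyl-3-[(E)-5-iodo-4-methylpent-4-enoyl]-1,3-oxazolidin-2-one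
Product: 10 (R)-4-benzyl-3-[(2R,4E)-2-hydroxy-5-iodo-4-methylpent-4-enoyl]-1,3-oxazolidin-2-one, via sodium enolate 9 (not isolated)
Conditions: NaHMDS (1.1 equiv), THF, −78 °C; then 3-phenyl-2-(phenylsulfonyl)oxaziridine (1.3 equiv), −78 °C; AcOH quench
Reagents that add atoms: 3-phenyl-2-(phenylsulfonyl)oxaziridine, O=S(=O)(N1OC1c1ccccc1)c1ccccc1
Why: Auxiliary-controlled enolate hydroxylation: the chelated (Z)-sodium enolate is oxidised by the N-sulfonyloxaziridine on the face opposite the benzyl group, which should set C2 as (R), and any minor diastereomer can be removed by chromatography.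

Step 5
Reactants: 10 (R)-4-benzyl-3-[(2R,4E)-2-hydroxy-5-iodo-4-methylpent-4-enoyl]-1,3-oxazolidin-2-one; 11 2-(trimethylsilyl)ethanol
Product: 13 2-(trimethylsilyl)ethyl (2R,4E)-2-hydroxy-5-iodo-4-methylpent-4-enoate, via bromomagnesium alkoxide 12 (not isolated)
Conditions: 11 (6 equiv), MeMgBr (3 equiv), THF, 0 °C; then 10, 0 °C to rt; cold dilute aq. HCl
Reagents that add atoms: none
Why: Transesterification of the N-acyloxazolidinone by a halomagnesium alkoxide attacks the exocyclic acyl carbon, releases the auxiliary and leaves C2 untouched because the α-hydroxyl is held as its magnesium alkoxide.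

Step 6
Reactants: 13 2-(trimethylsilyl)ethyl (2R,4E)-2-hydroxy-5-iodo-4-methylpent-4-enoate
Product: 14 2-(trimethylsilyl)ethyl (2R,4E)-5-iodo-4-methyl-2-[(trifluoromethylsulfonyl)oxy]pent-4-enoate
Conditions: Tf2O (1.2 equiv), 2,6-lutidine (1.5 equiv), CH2Cl2, −78 °C; cold silica filtration, used at once
Reagents that add atoms: trifluoromethanesulfonic anhydride, O=S(=O)(OS(=O)(=O)C(F)(F)F)C(F)(F)F
Why: O-Triflation of the secondary alcohol does not touch the C2–O bond, so the (R) configuration is retained in an α-triflyloxy ester that is an established SN2 electrophile.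

Step 7
Reactants: 14 2-(trimethylsilyl)ethyl (2R,4E)-5-iodo-4-methyl-2-[(trifluoromethylsulfonyl)oxy]pent-4-enoate; 15 ethyltriphenylphosphonium bromide; 16 carbon dioxide
Product: 21 (S)-5-[(E)-3-iodo-2-methylprop-2-en-1-yl]-3-methyl-4-[2-(trimethylsilyl)ethoxy]furan-2(5H)-one, via ethylidenephosphorane 17 (not isolated), via phosphonio carboxylate 18 (not isolated), via phosphonium triflate 19 (not isolated), via ester ylide 20 (not isolated)
Conditions: 15 (1.4 equiv), KHMDS (1.3 equiv), toluene, 0 °C; ylide cannula-filtered from KBr into CO2-saturated toluene (1 atm CO2), −78 to 0 °C; then 14 in MeCN, −20 °C to rt; then i-Pr2NEt (2 equiv), 75 °C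
Reagents that add atoms: none
Why: Proposed new method: the salt-free ylide 17 is carboxylated by CO2 to the phosphonio carboxylate 18, whose carboxylate oxygen (its only nucleophilic site at this stage) displaces the triflate of 14 by SN2 with inversion and so forms the O1–C5 bond; amine base then converts phosphonium salt 19 into the ester-stabilised ylide 20, whose carbon (C3) adds to the neighbouring ester carbonyl (C4) and, after loss of Ph3PO from the oxaphosphetane, leaves the C3=C4 enol ether. The closest known reaction types are the carboxylation of non-stabilised phosphorus ylides, the alkylation of carboxylates by α-triflyloxy esters, and the domino esterification/intramolecular Wittig olefination of α-hydroxy esters with ketenylidenetriphenylphosphorane, which passes through the same kind of acyl ylide ester and closes it onto the ester carbonyl to give 4-alkoxyfuran-2(5H)-ones. The only ring formed, the butenolide, is closed at the C3–C4 bond by 5-exo-trig attack of the ylide carbon on the ester C=O, a formal [3+2] union of an O1–C2–C3 unit (CO2 plus the ylide carbon with its methyl) with the C4–C5 unit of 14. The C5 stereocentre is controlled by the substrate: clean inversion of the (R)-triflate should give (S), and no enolate-forming base is present that could epimerise C5–H. The selectivities needed are substitution over elimination and over halide exchange (secured by the weakly basic, bromide-free carboxylate and by the α-ester triflate, which cannot ionise), 1:1 carboxylation without transylidation (secured by adding the ylide to excess CO2), and olefination of the ester carbonyl in preference to any intermolecular path (secured by the five-membered tether); the ester alkoxy group ends up as the removable protecting group on O4.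

Step 8
Reactants: 22 3-bromofuran; 23 4-bromofuran-2-carbaldehyde
Product: 25 (4-bromofuran-2-yl)(furan-3-yl)methanol (racemate), via furan-3-yllithium 24 (not isolated)
Conditions: n-BuLi (1.05 equiv), THF, −78 °C; then 23, −78 °C; H2O
Reagents that add atoms: none
Why: Bromine–lithium exchange followed by carbonyl addition: furan-3-yllithium is positionally stable at −78 °C and adds to the aldehyde faster than it exchanges with the ring bromide; the carbinol carbon loses its oxygen in step 9, so the racemate is carried on.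

Step 9
Reactants: 25 (4-bromofuran-2-yl)(furan-3-yl)methanol
Product: 26 4-bromo-2-(furan-3-ylmethyl)furan
Conditions: Et3SiH (3 equiv), CF3CO2H (5 equiv), CH2Cl2, −20 to 0 °C
Reagents that add atoms: none
Why: Ionic hydrogenation: protonation and loss of water give a carbocation stabilised by both furans, which excess triethylsilane should reduce faster than it can attack another furan.

Step 10
Reactants: 26 4-bromo-2-(furan-3-ylmethyl)furan; 27 but-3-en-1-ylzinc bromide
Product: 28 4-(but-3-en-1-yl)-2-(furan-3-ylmethyl)furan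
Conditions: Pd(OAc)2 (3 mol %), SPhos (6 mol %), THF, 50 °C
Reagents that add atoms: none
Why: Negishi coupling of a primary alkylzinc bromide with the furyl bromide; the bulky biaryl phosphine favours reductive elimination over β-hydride elimination.

Step 11
Reactants: 28 4-(but-3-en-1-yl)-2-(furan-3-ylmethyl)furan; 29 methacrolein
Product: 30 (E)-5-[5-(furan-3-ylmethyl)furan-3-yl]-2-methylpent-2-enal
Conditions: second-generation Hoveyda–Grubbs catalyst (5 mol %), 29 (8 equiv), CH2Cl2, 40 °C
Reagents that add atoms: none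
Why: Cross-metathesis of a terminal alkene with methacrolein should give the (E)-2-methyl-2-enal under thermodynamic control, the aromatic furans being inert to the ruthenium carbene.

Step 12
Reactants: 30 (E)-5-[5-(furan-3-ylmethyl)furan-3-yl]-2-methylpent-2-enal; 31 2,2'-methylenebis(4,4,5,5-tetramethyl-1,3,2-dioxaborolane)
Product: 33 2-[(1E,3E)-6-[5-(furan-3-ylmethyl)furan-3-yl]-3-methylhexa-1,3-dien-1-yl]-4,4,5,5-tetramethyl-1,3,2-dioxaborolane, via lithiated diborylmethane 32 (not isolated)
Conditions: 31 (1.3 equiv), LiTMP (1.25 equiv), THF, 0 °C; then 30, −78 °C to rt; H2O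
Reagents that add atoms: none
Why: Boron-Wittig olefination: the α-boryl carbanion adds 1,2 to the enal and syn-elimination of the boron–oxygen unit should give the (E)-alkenyl boronate, here the (1E,3E)-dienyl boronate.

Step 13
Reactants: 21 (S)-5-[(E)-3-iodo-2-methylprop-2-en-1-yl]-3-methyl-4-[2-(trimethylsilyl)ethoxy]furan-2(5H)-one; 33 2-[(1E,3E)-6-[5-(furan-3-ylmethyl)furan-3-yl]-3-methylhexa-1,3-dien-1-yl]-4,4,5,5-tetramethyl-1,3,2-dioxaborolane
Product: 34 (S)-5-[(2E,4E,6E)-9-[5-(furan-3-ylmethyl)furan-3-yl]-2,6-dimethylnona-2,4,6-trien-1-yl]-3-methyl-4-[2-(trimethylsilyl)ethoxy]furan-2(5H)-one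
Conditions: Pd(dppf)Cl2 (5 mol %), K3PO4 (3 equiv), THF/H2O, 40 °C, degassed, dark
Reagents that add atoms: none
Why: Suzuki–Miyaura coupling joins the two sp2 carbons with retention of both alkene geometries, so the (2E,4E,6E)-triene should result, and the mild phosphate base is not expected to epimerise C5 or open the vinylogous ester.

Step 14
Reactants: 34 (S)-5-[(2E,4E,6E)-9-[5-(furan-3-ylmethyl)furan-3-yl]-2,6-dimethylnona-2,4,6-trien-1-yl]-3-methyl-4-[2-(trimethylsilyl)ethoxy]furan-2(5H)-one
Product: 35 (S)-5-[(2E,4E,6E)-9-[5-(furan-3-ylmethyl)furan-3-yl]-2,6-dimethylnona-2,4,6-trien-1-yl]-4-hydroxy-3-methylfuran-2(5H)-one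
Conditions: TBAF (2 equiv), THF, 0 °C to rt; then cold dilute aq. HCl
Reagents that add atoms: none
Why: Fluoride attacks silicon and β-elimination expels ethene and the tetronate anion, a carboxylate-like leaving group, as in the cleavage of 2-(trimethylsilyl)ethyl esters; acidification gives the 4-hydroxy tautomer with C5 untouched.

**Compound list**
1 | pent-4-yn-1-ol | C#CCCCO | starting material
2 | [(E)-5-[(dimethylalumanyl)oxy]-2-methylpent-1-en-1-yl]dimethylalumane | C[Al](C)OCCC/C(C)=C/[Al](C)C | intermediate
3 | (E)-5-iodo-4-methylpent-4-en-1-ol | OCCC/C(C)=C/I | intermediate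
4 | (E)-5-iodo-4-methylpent-4-enal | O=CCC/C(C)=C/I | intermediate
5 | (E)-5-iodo-4-methylpent-4-enoic acid | OC(=O)CC/C(C)=C/I | intermediate
6 | (R)-4-benzyl-1,3-oxazolidin-2-one | O=C1N[C@H](Cc2ccccc2)CO1 | starting material
7 | (E)-5-iodo-4-methylpent-4-enoic pivalic anhydride | CC(C)(C)C(=O)OC(=O)CC/C(C)=C/I | intermediate
8 | (R)-4-benzyl-3-[(E)-5-iodo-4-methylpent-4-enoyl]-1,3-oxazolidin-2-one | O=C(CC/C(C)=C/I)N1[C@H](Cc2ccccc2)COC1=O | intermediate
9 | sodium (1Z,4E)-1-[(R)-4-benzyl-2-oxo-1,3-oxazolidin-3-yl]-5-iodo-4-methylpenta-1,4-dien-1-olate | [Na+].[O-]/C(=C\C/C(C)=C/I)N1[C@H](Cc2ccccc2)COC1=O | intermediate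
10 | (R)-4-benzyl-3-[(2R,4E)-2-hydroxy-5-iodo-4-methylpent-4-enoyl]-1,3-oxazolidin-2-one | O=C([C@H](O)C/C(C)=C/I)N1[C@H](Cc2ccccc2)COC1=O | intermediate
11 | 2-(trimethylsilyl)ethanol | C[Si](C)(C)CCO | starting material
12 | bromomagnesium 2-(trimethylsilyl)ethoxide | C[Si](C)(C)CCO[Mg]Br | intermediate
13 | 2-(trimethylsilyl)ethyl (2R,4E)-2-hydroxy-5-iodo-4-methylpent-4-enoate | C[Si](C)(C)CCOC(=O)[C@H](O)C/C(C)=C/I | intermediate
14 | 2-(trimethylsilyl)ethyl (2R,4E)-5-iodo-4-methyl-2-[(trifluoromethylsulfonyl)oxy]pent-4-enoate | C[Si](C)(C)CCOC(=O)[C@H](OS(=O)(=O)C(F)(F)F)C/C(C)=C/I | intermediate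
15 | ethyltriphenylphosphonium bromide | CC[P+](c1ccccc1)(c1ccccc1)c1ccccc1.[Br-] | starting material
16 | carbon dioxide | O=C=O | starting material
17 | ethylidenetriphenylphosphorane | CC=P(c1ccccc1)(c1ccccc1)c1ccccc1 | intermediate
18 | 2-(triphenylphosphonio)propanoate (zwitterion, racemic) | CC(C(=O)[O-])[P+](c1ccccc1)(c1ccccc1)c1ccccc1 | intermediate
19 | {1-[((2S,4E)-5-iodo-4-methyl-1-oxo-1-[2-(trimethylsilyl)ethoxy]pent-4-en-2-yl)oxy]-1-oxopropan-2-yl}triphenylphosphonium trifluoromethanesulfonate (both epimers at the phosphorus-bearing carbon) | CC(C(=O)O[C@@H](C/C(C)=C/I)C(=O)OCC[Si](C)(C)C)[P+](c1ccccc1)(c1ccccc1)c1ccccc1.[O-]S(=O)(=O)C(F)(F)F | intermediate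
20 | 2-(trimethylsilyl)ethyl (2S,4E)-5-iodo-4-methyl-2-{[2-(triphenyl-λ5-phosphanylidene)propanoyl]oxy}pent-4-enoate | CC(C(=O)O[C@@H](C/C(C)=C/I)C(=O)OCC[Si](C)(C)C)=P(c1ccccc1)(c1ccccc1)c1ccccc1 | intermediate
21 | (S)-5-[(E)-3-iodo-2-methylprop-2-en-1-yl]-3-methyl-4-[2-(trimethylsilyl)ethoxy]furan-2(5H)-one | CC1=C(OCC[Si](C)(C)C)[C@H](C/C(C)=C/I)OC1=O | intermediate
22 | 3-bromofuran | Brc1ccoc1 | starting material
23 | 4-bromofuran-2-carbaldehyde | O=Cc1cc(Br)co1 | starting material
24 | furan-3-yllithium | [Li]c1ccoc1 | intermediate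
25 | (4-bromofuran-2-yl)(furan-3-yl)methanol (racemate) | OC(c1ccoc1)c1cc(Br)co1 | intermediate
26 | 4-bromo-2-(furan-3-ylmethyl)furan | Brc1coc(Cc2ccoc2)c1 | intermediate
27 | but-3-en-1-ylzinc bromide | C=CCC[Zn]Br | starting material
28 | 4-(but-3-en-1-yl)-2-(furan-3-ylmethyl)furan | C=CCCc1coc(Cc2ccoc2)c1 | intermediate
29 | methacrolein (2-methylprop-2-enal) | C=C(C)C=O | starting material
30 | (E)-5-[5-(furan-3-ylmethyl)furan-3-yl]-2-methylpent-2-enal | O=C/C(C)=C/CCc1coc(Cc2ccoc2)c1 | intermediate
31 | 2,2'-methylenebis(4,4,5,5-tetramethyl-1,3,2-dioxaborolane) | CC1(C)OB(CB2OC(C)(C)C(C)(C)O2)OC1(C)C | starting material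
32 | [bis(4,4,5,5-tetramethyl-1,3,2-dioxaborolan-2-yl)methyl]lithium | [Li]C(B1OC(C)(C)C(C)(C)O1)B1OC(C)(C)C(C)(C)O1 | intermediate
33 | 2-[(1E,3E)-6-[5-(furan-3-ylmethyl)furan-3-yl]-3-methylhexa-1,3-dien-1-yl]-4,4,5,5-tetramethyl-1,3,2-dioxaborolane | CC1(C)OB(/C=C/C(C)=C/CCc2coc(Cc3ccoc3)c2)OC1(C)C | intermediate
34 | (S)-5-[(2E,4E,6E)-9-[5-(furan-3-ylmethyl)furan-3-yl]-2,6-dimethylnona-2,4,6-trien-1-yl]-3-methyl-4-[2-(trimethylsilyl)ethoxy]furan-2(5H)-one | CC1=C(OCC[Si](C)(C)C)[C@H](C/C(C)=C/C=C/C(C)=C/CCc2coc(Cc3ccoc3)c2)OC1=O | intermediate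
35 | (S)-5-[(2E,4E,6E)-9-[5-(furan-3-ylmethyl)furan-3-yl]-2,6-dimethylnona-2,4,6-trien-1-yl]-4-hydroxy-3-methylfuran-2(5H)-one | CC1=C(O)[C@H](C/C(C)=C/C=C/C(C)=C/CCc2coc(Cc3ccoc3)c2)OC1=O | target

**Step count and risks**
Total steps: 14. Longest linear sequence: 9 steps (steps 1 to 7, then 13 and 14); the boronate branch (steps 8 to 12) is 5 steps.

Steps most likely to fail:

Step 7 (proposed new method). The weakly nucleophilic phosphonio carboxylate may alkylate slowly, so that elimination of triflic acid from 14 or decarboxylation of the betaine takes over; transylidation during carboxylation would produce a carbon-nucleophilic ylide carboxylate; and the α-methyl ylide may olefinate the ester carbonyl sluggishly. The fallback uses known reactions only, sets out from 13 and comes back at 21. Mitsunobu esterification of 13 with propanoic acid (PPh3, DIAD, THF, 0 °C) forms the same O1–C5 bond with inversion and gives 2-(trimethylsilyl)ethyl (2S,4E)-5-iodo-4-methyl-2-(propanoyloxy)pent-4-enoate F1. Dieckmann condensation with LiHMDS (2.2 equiv, THF, −78 °C) then forms C3–C4 and gives (S)-4-hydroxy-5-[(E)-3-iodo-2-methylprop-2-en-1-yl]-3-methylfuran-2(5H)-one F2. Mitsunobu O-alkylation of F2 with 11 (PPh3, DIAD, THF) returns to 21.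

Step 5. Exchange with the bulky alkoxide outside its own alcohol as solvent may be slow, and attack at the ring carbonyl of the α-hydroxy imide (endocyclic cleavage or acyl migration) may compete. The fallback sets out from 10 and comes back at 13: hydrolysis with LiOH/H2O2 (THF/H2O, 0 °C) removes the auxiliary and gives (2R,4E)-2-hydroxy-5-iodo-4-methylpent-4-enoic acid F3, and carbodiimide esterification of F3 with excess 11 (EDC·HCl, cat. DMAP, CH2Cl2, 0 °C) gives 13.

Step 9. Under acid the furyl-stabilised cation may alkylate a second furan ring (oligomerisation), or a furan may ring-open before hydride transfer. The fallback avoids any carbocation, sets out from 23 and comes back at 26. NaBH4 reduction (MeOH, 0 °C) gives (4-bromofuran-2-yl)methanol F4, and MsCl/Et3N followed by LiCl (THF) gives 4-bromo-2-(chloromethyl)furan F5. Copper-catalysed alkylation (cat. Li2CuCl4, THF, −20 °C) of furan-3-ylmagnesium bromide F6, made from 24 and MgBr2, with F5 then gives 26.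

**Further compounds**
F1 | step 7 | 2-(trimethylsilyl)ethyl (2S,4E)-5-iodo-4-methyl-2-(propanoyloxy)pent-4-enoate | CCC(=O)O[C@@H](C/C(C)=C/I)C(=O)OCC[Si](C)(C)C
F2 | step 7 | (S)-4-hydroxy-5-[(E)-3-iodo-2-methylprop-2-en-1-yl]-3-methylfuran-2(5H)-one | CC1=C(O)[C@H](C/C(C)=C/I)OC1=O
F3 | step 5 | (2R,4E)-2-hydroxy-5-iodo-4-methylpent-4-enoic acid | OC(=O)[C@H](O)C/C(C)=C/I
F4 | step 9 | (4-bromofuran-2-yl)methanol | OCc1cc(Br)co1
F5 | step 9 | 4-bromo-2-(chloromethyl)furan | ClCc1cc(Br)co1
F6 | step 9 | furan-3-ylmagnesium bromide | Br[Mg]c1ccoc1
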